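**Retrosynthetic overview**
1. Feature: ring A carries oxygen on C5 and C8 (para), oxygen on C7 beside C8 and hydrogen on C6. C5–C8 map onto the four carbons of a monoalkoxy squarate, and C4a/C8a onto C3/C2 of a 4-pyranone (ring C).
2. Key disconnection C4a–C5: ring A by thermal ring expansion of the 4-hydroxy-4-(4-oxopyran-2-yl)cyclobutenone 10 to the 5,8-dihydroxyflavone 13.
3. C8–C8a: the 6-lithio derivative of 2-aryl-4-pyranone 8 adds to 3-isopropoxycyclobutenedione 3, made from diisopropyl squarate 1.
4. Ring order: ring B is bought in acid chloride 5, ring C is closed from an acylated 4-methoxybutenone (steps 2–3), ring A is closed last (step 5).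
5. End game: ether cleavage to 8-hydroxyluteolin 14, peracetate, 7-O-deacetylation, sulfation of O7, ammonolysis.

Key step: step 5

Remark: the target is drawn as the free hydrogen sulfate; the route ends at this acid, released from its ammonium salt with one equivalent of cold acid, and the salt is the form to store.
Remark: the pyranone is deprotonated with a lithium amide and not a magnesium amide, because a magnesium amide held by the carbonyl oxygen can be directed to C3 or C5.

**Route**

Step 1
Reactants: 1 diisopropyl squarate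
Product: 3 3-isopropoxycyclobut-3-ene-1,2-dione, via 4-hydroxy-2,3-diisopropoxycyclobut-2-en-1-one 2 (not isolated)
Conditions: LiAlH(OtBu)3 (1.1 equiv), THF, −78 → −10 °C; then 6 M HCl, CH2Cl2, rt
Reagents that add atoms: water, O
Why: The bulky hydride adds once to a squarate carbonyl to give racemic 2, and in acid its hydroxyl leaves to form an alkoxy-stabilised cyclobutenyl cation that takes up water at the far alkoxy carbon and loses isopropanol (1,3-carbonyl transposition of a squarate adduct), which removes the stereocenter.

Step 2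
Reactants: 4 (E)-4-methoxybut-3-en-2-one; 5 3,4-dimethoxybenzoyl chloride
Product: 7 (E)-1-(3,4-dimethoxyphenyl)-5-methoxypent-4-ene-1,3-dione, via lithium dienolate 6 (not isolated)
Conditions: LiN(SiMe3)2 (2.1 equiv), THF, −78 °C, 4 (2.1 equiv); then 5 (1.0 equiv), −78 → 0 °C; aq. NH4Cl
Reagents that add atoms: none
Why: Claisen-type C-acylation of the kinetic lithium enolate of a methyl ketone by an aroyl chloride, in which the second equivalent of enolate takes the acidic diketone proton and so prevents a second acylation.

Step 3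
Reactants: 7 (E)-1-(3,4-dimethoxyphenyl)-5-methoxypent-4-ene-1,3-dione
Product: 8 2-(3,4-dimethoxyphenyl)-4H-pyran-4-one
Conditions: CF3CO2H (cat.), toluene, rt
Reagents that add atoms: none
Why: Acid-catalysed addition of the enol oxygen to the beta-methoxy enone followed by loss of methanol (oxa-Michael addition–elimination) closes the 4-pyranone.

Step 4
Reactants: 8 2-(3,4-dimethoxyphenyl)-4H-pyran-4-one; 3 3-isopropoxycyclobut-3-ene-1,2-dione
Product: 10 rac-4-[6-(3,4-dimethoxyphenyl)-4-oxo-4H-pyran-2-yl]-4-hydroxy-3-isopropoxycyclobut-2-en-1-one, via 6-lithiopyranone 9 (not isolated)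
Conditions: lithium 2,2,6,6-tetramethylpiperidide (1.1 equiv, from the amine and n-BuLi), THF, −78 °C, 8 added slowly to the base, 10 min; then 3 (1.2 equiv), −78 °C; sat. aq. NH4Cl at −78 °C; chromatography on Et3N-washed silica
Reagents that add atoms: none
Why: The hindered lithium amide removes the hydrogen next to the ring oxygen (the site lithiated in N-methyl-4-pyridone, 4-quinolones, 3-substituted chromones and uracils), and the vinyllithium adds 1,2 to C2 of 3, the ketone-like carbonyl, because C1 is deactivated as a vinylogous ester; the carbinol carbon forms as a racemate and is lost in step 5.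

Step 5
Reactants: 10 rac-4-[6-(3,4-dimethoxyphenyl)-4-oxo-4H-pyran-2-yl]-4-hydroxy-3-isopropoxycyclobut-2-en-1-one
Product: 13 2-(3,4-dimethoxyphenyl)-5,8-dihydroxy-7-isopropoxy-4H-chromen-4-one, via dienylketene 11 (not isolated), via 4aH-chromene-4,5-dione 12 (not isolated)
Conditions: p-xylene (degassed, 0.02 M), 130 °C, Ar
Reagents that add atoms: none
Why: Heating opens the cyclobutenone by conrotatory four-electron cleavage of the bond between the carbonyl and the carbinol carbon, the hydroxyl rotating outward as donor groups do, so that the pyranonyl group ends up cis to the ketene in 11. The ketene carbon then bonds to pyranone C3, the nucleophilic alpha-carbon of the vinylogous ester, in a disrotatory six-electron electrocyclisation that closes the six-membered ring A (bond C4a–C5) to give dienone 12, and enolisation of the C4a hydrogen, which lies between two carbonyls, aromatises the ring. The closest known reaction is the thermal ring expansion of 4-aryl-, 4-heteroaryl- and 4-alkenyl-4-hydroxycyclobutenones to hydroquinones (Moore rearrangement). No stereocenter remains, since the carbinol carbon of 10 and C4a of 12 both become sp2. The step needs outward rotation of the hydroxyl, which is its electronic preference, and closure at one site only, which the substrate secures because the other neighbour of the pyranone carbon is the ring oxygen. Oxygen falls on C5, C7 and C8 and hydrogen on C6 because these atoms are the four squarate carbons of 10 in unchanged order.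

Step 6
Reactants: 13 2-(3,4-dimethoxyphenyl)-5,8-dihydroxy-7-isopropoxy-4H-chromen-4-one
Product: 14 8-hydroxyluteolin (hypolaetin)
Conditions: BBr3 (8 equiv), CH2Cl2, −78 °C → rt; ice-water, EtOAc, under Ar; crude used directly
Reagents that add atoms: none
Why: BBr3 cleaves aryl alkyl ethers by O-complexation and bromide attack on the alkyl group, the isopropyl group first and the two methyl groups on warming, while the flavone core is inert to the Lewis acid.

Step 7
Reactants: 14 8-hydroxyluteolin (hypolaetin)
Product: 15 8-hydroxyluteolin 5,7,8,3',4'-pentaacetate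
Conditions: Ac2O, pyridine, DMAP (cat.), rt
Reagents that add atoms: acetic anhydride, CC(=O)OC(C)=O
Why: DMAP-catalysed acylation esterifies all five phenols, the hydrogen-bonded 5-OH included, and turns the air-sensitive polyphenol into a stable ester that can be chromatographed.

Step 8
Reactants: 15 8-hydroxyluteolin 5,7,8,3',4'-pentaacetate
Product: 16 8-hydroxyluteolin 5,8,3',4'-tetraacetate (7-OH free)
Conditions: PhSH (1.1 equiv), imidazole (0.3 equiv), N-methylpyrrolidinone, 0 °C
Reagents that add atoms: none
Why: Thiophenoxide formed with imidazole takes the acetyl group of the most electrophilic ester, that on O7 (para to the C4 carbonyl, the most acidic phenol of a flavone), as in the known selective 7-O-deacetylation of flavone peracetates; an acetyl shift from O8 to O7 is uphill because the more acidic phenol stays free.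

Step 9
Reactants: 16 8-hydroxyluteolin 5,8,3',4'-tetraacetate (7-OH free)
Product: 17 pyridinium 5,8,3',4'-tetra-O-acetyl-8-hydroxyluteolin 7-sulfate
Conditions: SO3·pyridine (5 equiv), pyridine, 40 °C; precipitation with Et2O
Reagents that add atoms: sulfur trioxide–pyridine complex, O=S(=O)([O-])[n+]1ccccc1
Why: O-Sulfonation of the single free phenol by the SO3·amine complex gives the aryl sulfate monoester as its pyridinium salt, the acetates blocking the other four oxygens.

Step 10
Reactants: 17 pyridinium 5,8,3',4'-tetra-O-acetyl-8-hydroxyluteolin 7-sulfate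
Product: 19 8-hydroxyluteolin 7-sulfate, via ammonium 7-sulfate 18 (not isolated)
Conditions: NH3 (7 M in MeOH, degassed), 0 °C, Ar; evaporate; HCl (1.0 equiv, 0.1 M aq.), 0 °C; C18 silica, H2O/MeOH; lyophilise
Reagents that add atoms: none
Why: Ammonolysis cleaves aryl acetates quickly while the sulfate monoester anion is inert to base, and one equivalent of cold acid then protonates the salt without the long acid contact that hydrolyses aryl sulfates.

**Compound list**
1 | diisopropyl squarate (3,4-diisopropoxycyclobut-3-ene-1,2-dione) | CC(C)OC1=C(OC(C)C)C(=O)C1=O | starting material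
2 | rac-4-hydroxy-2,3-diisopropoxycyclobut-2-en-1-one | CC(C)OC1=C(OC(C)C)C(O)C1=O | intermediate
3 | 3-isopropoxycyclobut-3-ene-1,2-dione | CC(C)OC1=CC(=O)C1=O | intermediate
4 | (E)-4-methoxybut-3-en-2-one | CO/C=C/C(C)=O | starting material
5 | 3,4-dimethoxybenzoyl chloride | COc1ccc(C(Cl)=O)cc1OC | starting material
6 | lithium (E)-4-methoxybuta-1,3-dien-2-olate | C=C(O[Li])/C=C/OC | intermediate
7 | (E)-1-(3,4-dimethoxyphenyl)-5-methoxypent-4-ene-1,3-dione (largely enolised) | CO/C=C/C(=O)CC(=O)c1ccc(OC)c(OC)c1 | intermediate
8 | 2-(3,4-dimethoxyphenyl)-4H-pyran-4-one | COc1ccc(-c2cc(=O)cco2)cc1OC | intermediate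
9 | [6-(3,4-dimethoxyphenyl)-4-oxo-4H-pyran-2-yl]lithium | [Li]c1cc(=O)cc(-c2ccc(OC)c(OC)c2)o1 | intermediate
10 | rac-4-[6-(3,4-dimethoxyphenyl)-4-oxo-4H-pyran-2-yl]-4-hydroxy-3-isopropoxycyclobut-2-en-1-one | CC(C)OC1=CC(=O)C1(O)c1cc(=O)cc(-c2ccc(OC)c(OC)c2)o1 | intermediate
11 | (Z)-4-[6-(3,4-dimethoxyphenyl)-4-oxo-4H-pyran-2-yl]-4-hydroxy-3-isopropoxybuta-1,3-dien-1-one (dienylketene, pyranonyl cis to the ketene) | O=C=C/C(OC(C)C)=C(/O)c1cc(=O)cc(-c2ccc(OC)c(OC)c2)o1 | intermediate
12 | rac-2-(3,4-dimethoxyphenyl)-8-hydroxy-7-isopropoxy-4aH-chromene-4,5-dione | COc1ccc(C2=CC(=O)C3C(=O)C=C(OC(C)C)C(O)=C3O2)cc1OC | intermediate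
13 | 2-(3,4-dimethoxyphenyl)-5,8-dihydroxy-7-isopropoxy-4H-chromen-4-one | COc1ccc(-c2cc(=O)c3c(O)cc(OC(C)C)c(O)c3o2)cc1OC | intermediate
14 | 8-hydroxyluteolin (hypolaetin) | O=c1cc(-c2ccc(O)c(O)c2)oc2c(O)c(O)cc(O)c12 | intermediate
15 | 8-hydroxyluteolin 5,7,8,3',4'-pentaacetate | CC(=O)Oc1ccc(-c2cc(=O)c3c(OC(C)=O)cc(OC(C)=O)c(OC(C)=O)c3o2)cc1OC(C)=O | intermediate
16 | 8-hydroxyluteolin 5,8,3',4'-tetraacetate (7-OH free) | CC(=O)Oc1ccc(-c2cc(=O)c3c(OC(C)=O)cc(O)c(OC(C)=O)c3o2)cc1OC(C)=O | intermediate
17 | pyridinium 5,8,3',4'-tetra-O-acetyl-8-hydroxyluteolin 7-sulfate | CC(=O)Oc1ccc(-c2cc(=O)c3c(OC(C)=O)cc(OS(=O)(=O)[O-])c(OC(C)=O)c3o2)cc1OC(C)=O.c1cc[nH+]cc1 | intermediate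
18 | ammonium 8-hydroxyluteolin 7-sulfate | [NH4+].O=c1cc(-c2ccc(O)c(O)c2)oc2c(O)c(OS(=O)(=O)[O-])cc(O)c12 | intermediate
19 | 8-hydroxyluteolin 7-sulfate | O=c1cc(-c2ccc(O)c(O)c2)oc2c(O)c(OS(=O)(=O)O)cc(O)c12 | target

**Step count**
Total: 10 steps. Longest linear sequence: 9 steps (steps 2–10 from 4 and 5); step 1 is a one-step branch that joins at step 4.

**Steps most likely to fail**

Step 5 (ring expansion). The partly aromatic, electron-poor pyranone C2=C3 bond may capture the ketene too slowly. The ketene would then be lost to inward rotation of the hydroxyl and lactonisation, to dimerisation, or the hydroquinone would oxidise during long heating.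
- The fallback leaves the ring expansion and builds ring C on a bought ring A by known chemistry; it sets out from 5.
- 5 acylates commercial 2'-hydroxy-3',4',6'-trimethoxyacetophenone F1 in pyridine to give 2-acetyl-3,5,6-trimethoxyphenyl 3,4-dimethoxybenzoate F2.
- KOH in pyridine at 50 °C shifts the aroyl group from oxygen to carbon (Baker–Venkataraman rearrangement) to give 1-(3,4-dimethoxyphenyl)-3-(2-hydroxy-3,4,6-trimethoxyphenyl)propane-1,3-dione F3.
- H2SO4 in AcOH at 100 °C cyclodehydrates it to 5,7,8,3',4'-pentamethoxyflavone F4.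
- BBr3 in CH2Cl2 removes the five methyl groups and returns to the route at 14.

Step 4 (lithiation and addition). Deprotonation may occur at C3 or C5 beside the carbonyl instead of at C6, the lithiated pyranone may add to 8 that is not yet metalated, or the nucleophile may attack the alkoxy-bearing carbon of 3.
- The fallback sets out from 8 and replaces direct lithiation–addition by halogen–metal exchange on an isolated iodide.
- Lithium 2,2,6,6-tetramethylpiperidide is added at −78 °C to 8 premixed with ZnCl2·2LiCl, so that 9 is trapped at once as [6-(3,4-dimethoxyphenyl)-4-oxo-4H-pyran-2-yl]zinc chloride F5, which does not add to 8.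
- I2 converts it into 2-(3,4-dimethoxyphenyl)-6-iodo-4H-pyran-4-one F6, which is purified and whose substitution pattern is checked before use. If needed, the site of zincation can be steered further with a Lewis acid additive (MgCl2 or BF3·OEt2), as is known for chromones.
- Iodine–magnesium exchange with iPrMgCl·LiCl in THF at −78 °C gives [6-(3,4-dimethoxyphenyl)-4-oxo-4H-pyran-2-yl]magnesium chloride F7, free of amine, and addition of 3 returns to the route at 10.

Step 8 (7-O-deacetylation). A second acetyl group (on O4' or O5) may be lost, or acetyl may move from O8 to O7 before sulfation, so that a mixture of sulfates results.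
- The fallback sets out from 14 and sulfates the unprotected polyphenol directly.
- Tetrabutylammonium hydrogen sulfate and N,N'-dicyclohexylcarbodiimide in pyridine at 4 °C, a method in which the most acidic hydroxyl of a flavone (7-OH) reacts first, should give tetrabutylammonium 8-hydroxyluteolin 7-sulfate F8.
- KOAc in MeOH precipitates potassium 8-hydroxyluteolin 7-sulfate F9, and one equivalent of cold HCl followed by C18 chromatography returns to the route at 19.

**Further compounds**
F1 | step 5 | 2'-hydroxy-3',4',6'-trimethoxyacetophenone | CC(=O)c1c(O)c(OC)c(OC)cc1OC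
F2 | step 5 | 2-acetyl-3,5,6-trimethoxyphenyl 3,4-dimethoxybenzoate | CC(=O)c1c(OC)cc(OC)c(OC)c1OC(=O)c1ccc(OC)c(OC)c1
F3 | step 5 | 1-(3,4-dimethoxyphenyl)-3-(2-hydroxy-3,4,6-trimethoxyphenyl)propane-1,3-dione | COc1ccc(C(=O)CC(=O)c2c(OC)cc(OC)c(OC)c2O)cc1OC
F4 | step 5 | 5,7,8,3',4'-pentamethoxyflavone | COc1ccc(-c2cc(=O)c3c(OC)cc(OC)c(OC)c3o2)cc1OC
F5 | step 4 | [6-(3,4-dimethoxyphenyl)-4-oxo-4H-pyran-2-yl]zinc chloride | Cl[Zn]c1cc(=O)cc(-c2ccc(OC)c(OC)c2)o1
F6 | step 4 | 2-(3,4-dimethoxyphenyl)-6-iodo-4H-pyran-4-one | COc1ccc(-c2cc(=O)cc(I)o2)cc1OC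
F7 | step 4 | [6-(3,4-dimethoxyphenyl)-4-oxo-4H-pyran-2-yl]magnesium chloride | Cl[Mg]c1cc(=O)cc(-c2ccc(OC)c(OC)c2)o1
F8 | step 8 | tetrabutylammonium 8-hydroxyluteolin 7-sulfate | CCCC[N+](CCCC)(CCCC)CCCC.O=c1cc(-c2ccc(O)c(O)c2)oc2c(O)c(OS(=O)(=O)[O-])cc(O)c12
F9 | step 8 | potassium 8-hydroxyluteolin 7-sulfate | [K+].O=c1cc(-c2ccc(O)c(O)c2)oc2c(O)c(OS(=O)(=O)[O-])cc(O)c12
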